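The readings were computed on assumed constants; noise was put on by code.

Target is what the readings count, and the question is where it stands in this flask at the asked time.

| setting | Friday's | Thursday's | flask |
|---|---|---|---|
| substrate | 0.020 M | 0.020 M | 0.020 M |
| solid reagent | 0.011 M | 0.044 M | 0.0220 M |
| catalyst | 40 µM | 40 µM | 40 µM |
| remark | run made earlier | run made earlier |  |
| time |  |  | 4.0 min |

- Friday's (time / min: target / %, substrate / %): 1.33: 8, 93; 2.50: 19, 84; 4.00: 31, 72; 5.00: 39, 63
- Thursday's (time / min: target / %, substrate / %): 0.417: 0, 97; 0.833: 3, 96; 2.00: 15, 90; 5.00: 41, 64

(standard deviation of a reading: 1.5 percentage points)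

- as a solid, counted per litre of solution: solid reagent
- the numbers in the tables scatter with a standard deviation of 1.5 percentage points
- at the start none of the solid reagent is in solution

- the target standing at 4.0 min, as a percentage of the substrate charged
- the change that raises the amount of target at 4.0 min, in percent of the substrate charged most ("none" if none brings more than 2 percentage points) (noon / dawn / winter / none)
- amount of target at 4.0 min, in percent of the substrate charged, after winter

- noon: doubling the dissolution coefficient of the solid reagent, all else as stated
- dawn: doubling the amount of catalyst, all else as stated
- winter: doubling the solubility of the solid reagent, all else as stated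

What do you read from the curves? I replace each by its mean slope, target gained per minute as a fraction of the substrate charged: Friday's from 2.50 min to 5.00 min gives 0.0800 min⁻¹, Thursday's from 2.00 min to 5.00 min gives 0.0867 min⁻¹, and their mean is the running rate, the apparent zero-order rate of these readings, 0.0833 min⁻¹.

Does the solid charge matter? Thursday held 4.00 times Friday's solid, yet their readings at 5.00 min differ by 2 percentage points against a scatter of 1.5 points, so I use this rate for the flask, whose charge lies between them.

But substrate falls, so doesn't the line bend? Friday's slope is 0.0800 min⁻¹ before 4.00 min and 0.0800 min⁻¹ after it, with no bend visible up to 5.00 min.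

Your number? Stepping back from the mean of 40.0 % at 5.00 min to 4.0 min gives 31.7 %, and Friday's independent reading there, 31 %, lies within the scatter of it.

Which change? I choose winter and assume a running rate twice as great, which gives 63.3 %.

The forecast gave 32 % (29.5 % to 34 %) and, choosing winter, a lower 60 % (50 % to 66 %) than my figure, holding that “Doubling solubility doubles the dissolved level whichever limits”.

The flask gives 29.4 %; winter is best, gaining 24 points against 17 points for noon and 9 points for dawn, and reaches 53.8 %.

    substrate + partner + catalyst → target + catalyst, rate k1*[substrate]*[partner]*[catalyst]/(1 + ([substrate]/sat1)) (35.0 mM, k = 25000 L² mol⁻² s⁻¹)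
    solid reagent ⇌ partner, rate k2*(cs2 - [partner]) while solid is left; crystals form when [partner] > cs2 (solubility = 9.80 mM, k = 0.00480 s⁻¹)

Between 2.00 min and 4.00 min this flask gains 0.0888 min⁻¹, close to the running rate of 0.0833 min⁻¹. The same flask read at 10 min lies beyond the stretch the line was read from, and the line puts it at 81.7 %. It stands lower, at 75.1 % of target with 24.9 % of the substrate left.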